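In this flask one balance holds throughout: each starting material charged stands in one of its forms, and one side product counts as two of them.

starting material 0.050 M; time 1.5 h

    starting material → target (k1 = 0.0055 s⁻¹)
    other conformer → isomer of the product (k2 = 0.0035 s⁻¹)
    starting material ⇌ other conformer (K3 = 0.50, k3 = 0.0087 s⁻¹)
    starting material + target → side product (k4 = 0.094 M⁻¹ s⁻¹)
    crystals ⇌ target, rate k5*(cs5 - [target]) while solid is left; crystals form when [target] > cs5 (cs5 = 0.71 mM, k5 = 0.56 s⁻¹)

- percentages count the starting material that a species holds: one side product counts as two
- target is meant together with its crystals
- solid, in amounts per volume of the solution: crystals
- in a conversion other conformer counts as not yet reacted
- the reaction counts as stopped when no species that holds the starting material changes by six tenths of a point or more over the second half of the time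
- run time (flask): 1.5 h

- the state of affairs at 1.5 h: stopped, and by what, or still going (other conformer counts as not reacted) (it is still moving / all of the starting material has reacted / forward and back rates have come level)
- how much target there is at 1.5 h, in percent of the starting material charged
- how much isomer of the product there is at 1.5 h, in percent of the starting material charged
- how much side product there is at 1.5 h, in percent of the starting material charged
- amount of target if the flask were left three thousand times as long, in percent of the starting material charged

Minutes of the meeting on this flask. The first chemist solved the two ends. She reported that if exchange between the conformers outran both exits, [other conformer] would follow [starting material] through the equilibrium constant (Curtin–Hammett control). Target made over isomer made would then be the rate constant to target over the equilibrium constant times the rate constant to isomer, 3.14. If exchange were very slow, she said, each conformer formed would go on to isomer, and the ratio would be the rate constant to target over the forward exchange constant, 0.632.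

The second chemist joined the ends. He integrated the balance of other conformer over the run: what enters by exchange leaves by exchange back or as isomer, and the side reaction does not involve that species. With no other conformer at the start or at the end, the result is the sum of the two ends, 3.78, and he named this ρ, the selectivity factor, target made per isomer made. Target made, he added, is the target present plus 0.5 of the side product, and no concentration enters ρ. The first term is larger than the second, so this flask stands nearer the fast end.

The third chemist noted that the slower exit, the one to isomer, has a half-life of 3.30 min, far shorter than the 1.5 h run, so the two conformers should be used up. Before any side reaction, the meeting's split was 79.1% target to 20.9% isomer. It reckoned no further.

The forecast gave all of the starting material has reacted, with target 76.9%, isomer 20.7%, side product 2.37% and a long-time target of 76.9%: “Nothing further changes, so the long-time value is the same.”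

The simulation gives all of the starting material has reacted, with target 76.9%, isomer 20.7%, side product 2.36% and a long-time target of 76.9%. Target already stood at 76.6% after 0.300 h. Target plus 0.5 of the side product, over isomer, comes to 3.77 in this flask, against ρ of 3.78. In the neighbour flask charged with 0.020 M of starting material, the side product is 2.04% and the same ratio comes to 3.78.

Its constants belong to no real substance; no experiment stands behind them.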